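The locants are C1 (OMe), C2=C3 (C3 bears C7H2OBz), C4 (OH), C5 (OBz) and C6 (OH). The cyclohexene is disconnected at C3. This carbon is inserted as CBr2 into the C2=C4 double bond of a cyclopentene that carries C1, C6 and C5 with the configuration of sugar carbons C2–C4 of D-glucose. Silver-induced opening of the derived 6,6-dibromobicyclo[3.1.0]hexane expands the five-membered ring to the six-membered one. The step exploits the cis C4-OH/C5-OBz pair next to C2=C3: the C5 benzoate captures the allyl cation at C4 only, from its own face. One operation sets ring size, alkene position, the C4 stereocentre and a C3–Br handle for C7.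

Key step: step 8

Remark: target locants (C1–C7 as above) are used for 7–13 and sugar locants for 1–4. The benzylidene carbon of commercial 1 is taken as R (equatorial phenyl); it is lost in step 3.

Step 1
Reactants: 1 methyl 4,6-O-[(R)-benzylidene]-α-D-glucopyranoside
Product: 2 methyl 4,6-O-benzylidene-2-O-methyl-α-D-glucopyranoside
Conditions: MeI, Bu4NHSO4 (cat.), aq NaOH, CH2Cl2, reflux
Reagents that add atoms: iodomethane, CI
Why: Phase-transfer Williamson etherification, in which the 2-OH (acidified by the neighbouring anomeric centre) is the hydroxyl extracted as its ion pair, so monomethylation should fall on O2 and no stereocentre is touched.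

Step 2
Reactants: 2 methyl 4,6-O-benzylidene-2-O-methyl-α-D-glucopyranoside
Product: 3 methyl 3-O-benzoyl-4,6-O-benzylidene-2-O-methyl-α-D-glucopyranoside
Conditions: BzCl, pyridine, DMAP (cat.), 0 °C to rt
Reagents that add atoms: benzoyl chloride, O=C(Cl)c1ccccc1
Why: DMAP-catalysed esterification caps the only free hydroxyl with an ester that later leaves together with the second benzoate.

Step 3
Reactants: 3 methyl 3-O-benzoyl-4,6-O-benzylidene-2-O-methyl-α-D-glucopyranoside
Product: 4 methyl 3,4-di-O-benzoyl-6-bromo-6-deoxy-2-O-methyl-α-D-glucopyranoside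
Conditions: NBS, BaCO3, CCl4, reflux
Reagents that add atoms: N-bromosuccinimide, O=C1CCC(=O)N1Br
Why: Hanessian–Hullar reaction, in which radical bromination of the acetal C–H and ionic fragmentation with bromide attack at primary C6 give the 6-bromide and leave a benzoate on O4, the oxygen that becomes O5 of the target.

Step 4
Reactants: 4 methyl 3,4-di-O-benzoyl-6-bromo-6-deoxy-2-O-methyl-α-D-glucopyranoside
Product: 5 (2R,3S,4R)-3,4-bis(benzoyloxy)-2-methoxyhex-5-enal
Conditions: Zn dust (activated), iPrOH–H2O, reflux
Reagents that add atoms: none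
Why: Vasella fragmentation, in which zinc insertion into C6–Br and Grob-type expulsion of the ring oxygen release C1 as the aldehyde and C5=C6 as the alkene under near-neutral conditions that leave C2–C4 and both esters untouched.

Step 5
Reactants: 5 (2R,3S,4R)-3,4-bis(benzoyloxy)-2-methoxyhex-5-enal
Product: 6 (3S,4R,5R)-3-methoxyhepta-1,6-diene-4,5-diyl dibenzoate
Conditions: Zn, CH2Br2, TiCl4, THF–CH2Cl2, 0 °C to rt
Reagents that add atoms: dibromomethane, BrCBr
Why: Takai–Lombardo methylenation, whose non-basic reagent takes the aldehyde in preference to the benzoates and avoids the β-elimination of the 3-benzoate and the epimerisation at the α-methoxy carbon that a basic ylide could cause.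

Step 6
Reactants: 6 (3S,4R,5R)-3-methoxyhepta-1,6-diene-4,5-diyl dibenzoate
Product: 7 (1R,2R,5S)-5-methoxycyclopent-3-ene-1,2-diyl dibenzoate (all-trans; C6-OBz, C5-OBz and C1-OMe in target locants)
Conditions: second-generation Grubbs catalyst (cat.), CH2Cl2, 40 °C
Reagents that add atoms: none
Why: Ring-closing metathesis of two monosubstituted alkenes to an unstrained cyclopentene, driven by loss of ethene, with the three stereocentres untouched.

Step 7
Reactants: 7 (1R,2R,5S)-5-methoxycyclopent-3-ene-1,2-diyl dibenzoate
Product: 8 6,6-dibromo-4-methoxybicyclo[3.1.0]hexane-2,3-diyl dibenzoate (CBr2 bridge anti to C1-OMe and C5-OBz)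
Conditions: PhHgCBr3, benzene, 80 °C
Reagents that add atoms: phenyl(tribromomethyl)mercury, BrC(Br)(Br)[Hg]c1ccccc1
Why: Dibromocarbene transfer from the Seyferth reagent is neutral (esters survive) and is the classical answer to poorly nucleophilic alkenes, and the concerted cis [2+1] addition from the face opposite the two allylic substituents sets the two bridgehead centres, both of which are erased in step 8.

Step 8
Reactants: 8 6,6-dibromo-4-methoxybicyclo[3.1.0]hexane-2,3-diyl dibenzoate
Product: 11 (1S,4S,5S,6S)-3-bromo-1-methoxycyclohex-2-ene-4,5,6-triol (target locants), via benzoxonium tetrafluoroborate 9 (not isolated), via hydroxy dibenzoate 10 (not isolated)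
Conditions: AgBF4, ClCH2CH2Cl, 60 °C, dark; then THF–H2O, rt, filter; then K2CO3, MeOH, rt
Reagents that add atoms: none
Why: Silver ion abstracts the endo bromide of 8 while the C2–C4 bond opens in a disrotatory two-electron electrocyclic process, so the five-membered ring C1-C2-C4-C5-C6 becomes the six-membered ring with a 3-bromoallyl cation over C2-C3-C4, strain release paying for a cation flanked by C–O dipoles. The closest known reaction type is the silver-promoted ring expansion of ring-fused gem-dibromocyclopropanes with capture of the allyl cation by a tethered heteroatom nucleophile, joined here to classical neighbouring-group participation of an ester. The carbonyl oxygen of the C5 benzoate closes the transient 1,3-dioxolan-2-ylium ring of 9 in a 5-exo-trig mode, and because this ring can only be cis-fused, the C5 stereocentre places the new C4–O bond on its own face. The step needs attack at C4 and not at C2, which is secured because C1 carries only a non-participating methyl ether and the C6 benzoate could reach either terminus only through a bridged six-membered ion that demands three axial substituents. Water converts 9 into hydroxy benzoate 10 (axial C4 ester expected, the O5 ester would converge) and methanolysis strips both benzoates, the new O4 being the former carbonyl oxygen. The exo bromide stays on C3 as the handle for C7, and the bridgehead centres of 8 vanish, so the face of carbene addition is of no consequence.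

Step 9
Reactants: 11 (1S,4S,5S,6S)-3-bromo-1-methoxycyclohex-2-ene-4,5,6-triol
Product: 12 (1S,4R,5R,6S)-3-(hydroxymethyl)-1-methoxycyclohex-2-ene-4,5,6-triol (target locants)
Conditions: Bu3SnCH2OH, Pd(PPh3)4 (cat.), 1,4-dioxane, 100 °C
Reagents that add atoms: (tributylstannyl)methanol, OC[Sn](CCCC)(CCCC)CCCC
Why: Stille hydroxymethylation (oxidative addition of zerovalent palladium into C3–Br, transmetalation, reductive elimination) keeps the alkene in place and tolerates free hydroxyls, and prior removal of the esters leaves no allylic ester that palladium could ionise.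

Step 10
Reactants: 12 (1S,4R,5R,6S)-3-(hydroxymethyl)-1-methoxycyclohex-2-ene-4,5,6-triol
Product: 13 target, (1S,4R,5R,6R)-5-benzoyloxy-3-(benzoyloxymethyl)-1-methoxycyclohex-2-ene-4,6-diol (target locants)
Conditions: BzCl (2 equiv), Fe(acac)3 (cat.), iPr2NEt, MeCN, rt
Reagents that add atoms: benzoyl chloride, O=C(Cl)c1ccccc1
Why: Catalyst-controlled site-selective acylation, resting on the fact that 12 is the carbocyclic counterpart of a methyl β-galactopyranoside (C1, C6, C5, C4, C3, C7 for sugar C1–C6), a class that gives 3,6-diesters in this reaction type: the iron centre chelates the cis C4/C5 diol and activates its equatorial O5, the primary allylic O7 reacts by intrinsic nucleophilicity, and pseudoaxial O4 and the O6 next to OMe stay free.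

Compound list
1 | methyl 4,6-O-[(R)-benzylidene]-α-D-glucopyranoside | c1ccccc1[C@@H]2OC[C@H]3O[C@H](OC)[C@H](O)[C@@H](O)[C@@H]3O2 | starting material
2 | methyl 4,6-O-benzylidene-2-O-methyl-α-D-glucopyranoside | c1ccccc1[C@@H]2OC[C@H]3O[C@H](OC)[C@H](OC)[C@@H](O)[C@@H]3O2 | intermediate
3 | methyl 3-O-benzoyl-4,6-O-benzylidene-2-O-methyl-α-D-glucopyranoside | c1ccccc1[C@@H]2OC[C@H]3O[C@H](OC)[C@H](OC)[C@@H](OC(=O)c4ccccc4)[C@@H]3O2 | intermediate
4 | methyl 3,4-di-O-benzoyl-6-bromo-6-deoxy-2-O-methyl-α-D-glucopyranoside | BrC[C@H]1O[C@H](OC)[C@H](OC)[C@@H](OC(=O)c2ccccc2)[C@@H]1OC(=O)c3ccccc3 | intermediate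
5 | (2R,3S,4R)-3,4-bis(benzoyloxy)-2-methoxyhex-5-enal | O=C[C@H](OC)[C@@H](OC(=O)c1ccccc1)[C@H](OC(=O)c2ccccc2)C=C | intermediate
6 | (3S,4R,5R)-3-methoxyhepta-1,6-diene-4,5-diyl dibenzoate | C=C[C@H](OC)[C@@H](OC(=O)c1ccccc1)[C@H](OC(=O)c2ccccc2)C=C | intermediate
7 | (1R,2R,5S)-5-methoxycyclopent-3-ene-1,2-diyl dibenzoate | CO[C@H]1C=C[C@@H](OC(=O)c2ccccc2)[C@@H]1OC(=O)c3ccccc3 | intermediate
8 | 6,6-dibromo-4-methoxybicyclo[3.1.0]hexane-2,3-diyl dibenzoate, CBr2 bridge anti to OMe and to the adjacent benzoate | CO[C@H]1[C@@H]2C(Br)(Br)[C@@H]2[C@@H](OC(=O)c3ccccc3)[C@@H]1OC(=O)c4ccccc4 | intermediate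
9 | cis-fused 2-phenyl-1,3-dioxolan-2-ylium (benzoxonium) tetrafluoroborate across O4/O5 of the 3-bromocyclohexene | CO[C@H]1C=C(Br)[C@H]2[O+]=C(c3ccccc3)O[C@H]2[C@@H]1OC(=O)c4ccccc4.F[B-](F)(F)F | intermediate
10 | 4,6-di-O-benzoyl-3-bromo-1-methoxycyclohex-2-ene-4,5,6-triol (C5-OH free, O4 cis to O5) | CO[C@H]1C=C(Br)[C@@H](OC(=O)c2ccccc2)[C@@H](O)[C@@H]1OC(=O)c3ccccc3 | intermediate
11 | (1S,4S,5S,6S)-3-bromo-1-methoxycyclohex-2-ene-4,5,6-triol | CO[C@H]1C=C(Br)[C@@H](O)[C@@H](O)[C@@H]1O | intermediate
12 | (1S,4R,5R,6S)-3-(hydroxymethyl)-1-methoxycyclohex-2-ene-4,5,6-triol | CO[C@H]1C=C(CO)[C@@H](O)[C@@H](O)[C@@H]1O | intermediate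
13 | CNP0349013.6, (1S,4R,5R,6R)-5-benzoyloxy-3-(benzoyloxymethyl)-1-methoxycyclohex-2-ene-4,6-diol | CO[C@H]1C=C(COC(=O)c2ccccc2)[C@@H](O)[C@@H](OC(=O)c2ccccc2)[C@@H]1O | target

Total step count: 10. Longest linear sequence: 10.

Steps most likely to fail

Step 8. Ionisation of the electron-poor dibromocyclopropane may be slow. The allyl cation may also lose a proton and aromatise before it is captured. The fallback separates the pericyclic event from the substitution.
- It sets out from 8. Heating without silver (o-xylene, 140 °C) should give the 3,4-dibromocyclohexene dibenzoate F1 by thermal disrotatory opening with migration of the endo bromide.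
- The allylic C4 bromide of F1 ionises far more readily than a cyclopropyl bromide. AgOAc in moist acetic acid at rt (Woodward–Prévost conditions) replaces it with participation of the C5 benzoate.
- The route is rejoined at 10, and K2CO3 in MeOH then gives 11.

Step 7. Carbene transfer to an alkene deactivated by two allylic C–O bonds may be outrun by thermal decay of the reagent. The fallback changes the electronics of the substrate.
- It sets out from 7. Methanolysis (K2CO3, MeOH) gives the cyclopentenediol F2, and TBSOTf with 2,6-lutidine gives the bis(silyl ether) F3.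
- This richer, base-stable alkene takes up CBr2 under phase-transfer conditions (CHBr3, 50 % aq NaOH, BnEt3NCl) to give the silylated dibromocyclopropane F4.
- Bu4NF releases the dibromocyclopropane diol F5, and BzCl in pyridine comes back to the route at 8.

Step 10. Discrimination between O5 and O6 may be insufficient, or acylation may run on to a third ester. The fallback separates the two acylations and puts each under its own catalyst.
- It sets out from 12. A lipase (immobilised Candida antarctica lipase B) with vinyl benzoate acylates only the primary hydroxyl and gives the 7-O-monobenzoate F6.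
- Borinic acid catalysis (Ph2BOCH2CH2NH2 cat., BzCl, iPr2NEt, MeCN) binds the cis C4/C5 diol and acylates its equatorial oxygen. The route is rejoined at 13.

Further compounds
F1 | step 8 | 3,4-dibromo-1-methoxycyclohex-2-ene-5,6-diyl dibenzoate, C4-Br trans to C5-OBz | CO[C@H]1C=C(Br)[C@H](Br)[C@@H](OC(=O)c2ccccc2)[C@@H]1OC(=O)c3ccccc3
F2 | step 7 | all-trans 5-methoxycyclopent-3-ene-1,2-diol | CO[C@H]1C=C[C@@H](O)[C@@H]1O
F3 | step 7 | bis(tert-butyldimethylsilyl) ether of F2 | CO[C@H]1C=C[C@@H](O[Si](C)(C)C(C)(C)C)[C@@H]1O[Si](C)(C)C(C)(C)C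
F4 | step 7 | 6,6-dibromo-4-methoxy-2,3-bis(tert-butyldimethylsilyloxy)bicyclo[3.1.0]hexane | CO[C@H]1[C@@H]2C(Br)(Br)[C@@H]2[C@@H](O[Si](C)(C)C(C)(C)C)[C@@H]1O[Si](C)(C)C(C)(C)C
F5 | step 7 | 6,6-dibromo-4-methoxybicyclo[3.1.0]hexane-2,3-diol | CO[C@H]1[C@@H]2C(Br)(Br)[C@@H]2[C@@H](O)[C@@H]1O
F6 | step 10 | 3-(benzoyloxymethyl)-1-methoxycyclohex-2-ene-4,5,6-triol | CO[C@H]1C=C(COC(=O)c2ccccc2)[C@@H](O)[C@@H](O)[C@@H]1O
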